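## Retrosynthetic overview

1. Target 8 ⇒ two acyl C–O disconnections (angelate on O7 from angelic acid 6, acetate on O9) ⇒ diol 4.
2. Diol 4 ⇒ two C–O disconnections at unactivated ring methylenes (C9–O, then C7–O; the key step, one pot, enzymatic) ⇒ enone 2.
3. Enone 2 ⇒ C1=O disconnection (allylic C–H oxidation) ⇒ (+)-α-longipinene 1.
4. Ring order: no ring is formed. The cyclobutane, cyclohexene and cycloheptane rings of 1 are carried through intact, so every bond made in the route is a C–O bond.

Assumption: commercial (+)-α-longipinene, a turpentine sesquiterpene, is taken to be the (1R,2S,7R,8R) hydrocarbon and to count as a cheap starting material; that configuration is the ring configuration of the target.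

Numbering (longipinane): C1 (C=O), C2=C3 (Me on C3), C4 (bridgehead CH), C5 (cyclobutane CH), C6 (CMe2), C7, C8, C9, C10 (quaternary, Me), C11 (bridgehead CH next to C1); extra bonds C4–C10 and C5–C11. On the seven-membered ring, α is the face on the side of C11 and β the face on the side of C4; the target is then the 7β,9α-diester (7R,9R), with the two oxygens trans.

## Route

Step 1
Reactants: 1 (+)-α-longipinene
Product: 2 longipin-2-en-1-one (vulgarone B)
Conditions: Rh2(cap)4 (dirhodium tetrakis(caprolactamate), 1 mol%), t-BuOOH (70% aq., 5 equiv), K2CO3 (0.5 equiv), CH2Cl2, 25 °C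
Reagents that add atoms: tert-butyl hydroperoxide CC(C)(C)OO
Why: Radical allylic C–H oxidation of the Doyle type: the tert-butylperoxyl radical takes the only secondary allylic hydrogen (C1–H2; the bridgehead C4–H cannot give a planar allyl radical and the vinyl methyl is primary) and the allyl peroxide collapses to the enone, as in α-pinene to verbenone; no stereocenter is formed.

Step 2
Reactants: 2 longipin-2-en-1-one
Product: 4 7β,9α-dihydroxylongipin-2-en-1-one, via 9α-hydroxylongipin-2-en-1-one 3 (not isolated)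
Conditions: P450 BM3 (CYP102A1) variant A, then variant B (0.1 mol% each, cell lysate), NADP+ (cat.), D-glucose (3 equiv), glucose dehydrogenase, air, K2HPO4/KH2PO4 buffer pH 8.0, 2% DMSO, 25 °C
Reagents that add atoms: dioxygen O=O
Why: Proposed new method: two active-site variants of P450 BM3, evolved on 2 (variant A) and on 3 (variant B), put oxygen from O2 into C9–Hα and then C7–Hβ; the iron-oxo porphyrin radical cation abstracts the hydrogen held over the heme and the hydroxyl rebounds on the same face far faster than the cyclobutylcarbinyl radical at C9 can ring-open, so each OH replaces its hydrogen with retention (9R, then 7R); the site choice (C9 and C7, each next to a quaternary carbon, instead of the innately preferred C8) comes from binding, with the C1 carbonyl (and in the second round the new 9α-OH) hydrogen-bonded to an engineered polar residue, while the enone has already removed the allylic CH2 and made the alkene too electron-poor for epoxidation; the closest known reaction type is the P450 BM3-variant hydroxylation of sclareolide at C3 (a methylene next to a gem-dimethyl carbon) and of sesquiterpene lactones at unactivated ring methylenes.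

Step 3
Reactants: 4 7β,9α-dihydroxylongipin-2-en-1-one
Product: 5 9α-acetoxy-7β-hydroxylongipin-2-en-1-one
Conditions: Ac2O (1.05 equiv), pyridine, CH2Cl2, −20 °C
Reagents that add atoms: acetic anhydride CC(=O)OC(C)=O
Why: Kinetic mono-acylation: the 9α-OH, next to the tied-back cyclobutane carbon C10, is expected to be less shielded than the 7β-OH, which is gauche to the gem-dimethyl group on C6, and the trans-1,3 arrangement of the two oxygens rules out later acyl migration; no stereocenter is touched.

Step 4
Reactants: 5 9α-acetoxy-7β-hydroxylongipin-2-en-1-one, 6 angelic acid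
Product: 8 9α-acetoxy-7β-angeloyloxylongipin-2-en-1-one (target), via angeloyl 2,4,6-trichlorobenzoyl anhydride 7 (not isolated)
Conditions: 6 (3 equiv), 2,4,6-Cl3C6H2COCl (3 equiv), Et3N (3 equiv), toluene, 25 °C, 2 h; then 5, 80 °C, 24 h (no DMAP)
Reagents that add atoms: 2,4,6-trichlorobenzoyl chloride O=C(Cl)c1c(Cl)cc(Cl)cc1Cl
Why: Yamaguchi-type mixed-anhydride esterification without DMAP, the usual way to angeloylate a hindered secondary alcohol without Z-to-E isomerisation to the tiglate; the alcohol attacks the less hindered angeloyl carbonyl of 7, and C7 keeps its configuration because only the O–H bond reacts.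

## Compound list

1 | (+)-α-longipinene, (1R,2S,7R,8R)-2,6,6,9-tetramethyltricyclo[5.4.0.0(2,8)]undec-9-ene | C1CC[C@@]2(C)[C@@H]3CC=C(C)[C@H]2[C@@H]3C1(C)C | starting material
2 | (4R,5S,10R,11R)-longipin-2-en-1-one (vulgarone B) | C1CC[C@@]2(C)[C@@H]3C(=O)C=C(C)[C@H]2[C@@H]3C1(C)C | intermediate
3 | (4R,5S,9R,10R,11R)-9α-hydroxylongipin-2-en-1-one | C1C[C@@H](O)[C@@]2(C)[C@@H]3C(=O)C=C(C)[C@H]2[C@@H]3C1(C)C | intermediate
4 | (4R,5S,7R,9R,10R,11R)-7β,9α-dihydroxylongipin-2-en-1-one | O[C@@H]1C[C@@H](O)[C@@]2(C)[C@@H]3C(=O)C=C(C)[C@H]2[C@@H]3C1(C)C | intermediate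
5 | (4R,5S,7R,9R,10R,11R)-9α-acetoxy-7β-hydroxylongipin-2-en-1-one | O[C@@H]1C[C@@H](OC(C)=O)[C@@]2(C)[C@@H]3C(=O)C=C(C)[C@H]2[C@@H]3C1(C)C | intermediate
6 | angelic acid, (Z)-2-methylbut-2-enoic acid | C/C=C(/C)C(=O)O | starting material
7 | angeloyl 2,4,6-trichlorobenzoyl anhydride, (Z)-2-methylbut-2-enoic 2,4,6-trichlorobenzoic anhydride | C/C=C(/C)C(=O)OC(=O)c1c(Cl)cc(Cl)cc1Cl | intermediate
8 | (4R,5S,7R,9R,10R,11R)-9α-acetoxy-7β-[(Z)-2-methylbut-2-enoyloxy]longipin-2-en-1-one, CNP0260482.1 | C/C=C(/C)C(=O)O[C@@H]1C[C@@H](OC(C)=O)[C@@]2(C)[C@@H]3C(=O)C=C(C)[C@H]2[C@@H]3C1(C)C | target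

## Step count

Total steps: 4. Longest linear sequence: 4 steps (1 → 2 → 4 → 5 → 8).

## Three steps most likely to fail

**Step 2 (the proposed new step).** Risks: no variant pair with the needed site and face selectivity, competing oxidation at C8 or at the vinyl methyl, or over-oxidation of the new alcohols to ketones.

Fallback, known reactions only; it sets out from 2 and comes back at 4. It is eight operations long and only justified if the enzymatic route fails outright.
- Oxidise the innately most reactive methylene, C8, with [Fe((S,S)-PDP)(MeCN)2](SbF6)2, H2O2 and AcOH in MeCN (White–Chen methylene oxidation) to longipin-2-ene-1,8-dione F1.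
- Use the new ketone to activate both neighbours: D-proline (30 mol%) and nitrosobenzene (3 equiv) in DMSO, a double α-aminoxylation known to give the trans bis-adduct under catalyst control (D-proline is expected to give 7S,9S), to reach 7β,9α-bis(anilinooxy)longipin-2-ene-1,8-dione F2.
- Cleave the N–O bonds with Zn and AcOH to 7β,9α-dihydroxylongipin-2-ene-1,8-dione F3.
- Acetylate with Ac2O, DMAP and pyridine to 7β,9α-diacetoxylongipin-2-ene-1,8-dione F4.
- Reduce the saturated, doubly α-oxygenated ketone with Zn(BH4)2 in Et2O at −20 °C (non-basic, so no acetyl shift) to 7β,9α-diacetoxy-8-hydroxylongipin-2-en-1-one F5; either C8 epimer serves.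
- Treat with 1,1'-thiocarbonyldiimidazole in 1,2-dichloroethane at 70 °C to give 7β,9α-diacetoxy-8-(imidazol-1-ylcarbonothioyloxy)longipin-2-en-1-one F6.
- Barton–McCombie deoxygenation with Bu3SnH and AIBN in toluene at 90 °C gives 7β,9α-diacetoxylongipin-2-en-1-one F7.
- Methanolysis with K2CO3 in MeOH gives 4.

**Step 3.** Risk: the two hindered secondary hydroxyls may acetylate at similar rates, or in the opposite order.

Fallback; it sets out from 2 and comes back at 5. Differentiate the oxygens by the order in which they are introduced instead of by acylation rate. Run step 2 with variant A alone and isolate 3. Acetylate its single hydroxyl (Ac2O, DMAP, pyridine) to 9α-acetoxylongipin-2-en-1-one F8. Then hydroxylate C7–Hβ with purified, esterase-free variant B, which gives 5 directly.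

**Step 4.** Risks: sluggish acylation of the neopentyl-type 7β-OH, and Z-to-E isomerisation of the angelate to the tiglate at 80 °C.

Fallback; it sets out from 5 and comes back at 8. Build the Z-alkene on the molecule instead of transferring it. Esterify 5 with 2-[bis(2,2,2-trifluoroethoxy)phosphoryl]propanoic acid (N,N'-diisopropylcarbodiimide, DMAP, CH2Cl2) to 9α-acetoxy-7β-{2-[bis(2,2,2-trifluoroethoxy)phosphoryl]propanoyloxy}longipin-2-en-1-one F9. Then run a Still–Gennari olefination (KN(SiMe3)2, 18-crown-6, THF, −78 °C, then acetaldehyde), which gives the Z-trisubstituted enoate, i.e. 8.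

## Further compounds

F1 | step 2 | longipin-2-ene-1,8-dione | C1C(=O)C[C@@]2(C)[C@@H]3C(=O)C=C(C)[C@H]2[C@@H]3C1(C)C
F2 | step 2 | 7β,9α-bis(anilinooxy)longipin-2-ene-1,8-dione | c4ccccc4NO[C@@H]1C(=O)[C@@H](ONc5ccccc5)[C@@]2(C)[C@@H]3C(=O)C=C(C)[C@H]2[C@@H]3C1(C)C
F3 | step 2 | 7β,9α-dihydroxylongipin-2-ene-1,8-dione | O[C@@H]1C(=O)[C@@H](O)[C@@]2(C)[C@@H]3C(=O)C=C(C)[C@H]2[C@@H]3C1(C)C
F4 | step 2 | 7β,9α-diacetoxylongipin-2-ene-1,8-dione | CC(=O)O[C@@H]1C(=O)[C@@H](OC(C)=O)[C@@]2(C)[C@@H]3C(=O)C=C(C)[C@H]2[C@@H]3C1(C)C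
F5 | step 2 | 7β,9α-diacetoxy-8-hydroxylongipin-2-en-1-one (C8 epimers) | CC(=O)O[C@@H]1C(O)[C@@H](OC(C)=O)[C@@]2(C)[C@@H]3C(=O)C=C(C)[C@H]2[C@@H]3C1(C)C
F6 | step 2 | 7β,9α-diacetoxy-8-(imidazol-1-ylcarbonothioyloxy)longipin-2-en-1-one (C8 epimers) | CC(=O)O[C@@H]1C(OC(=S)n4ccnc4)[C@@H](OC(C)=O)[C@@]2(C)[C@@H]3C(=O)C=C(C)[C@H]2[C@@H]3C1(C)C
F7 | step 2 | 7β,9α-diacetoxylongipin-2-en-1-one | CC(=O)O[C@@H]1C[C@@H](OC(C)=O)[C@@]2(C)[C@@H]3C(=O)C=C(C)[C@H]2[C@@H]3C1(C)C
F8 | step 3 | 9α-acetoxylongipin-2-en-1-one | C1C[C@@H](OC(C)=O)[C@@]2(C)[C@@H]3C(=O)C=C(C)[C@H]2[C@@H]3C1(C)C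
F9 | step 4 | 9α-acetoxy-7β-{2-[bis(2,2,2-trifluoroethoxy)phosphoryl]propanoyloxy}longipin-2-en-1-one (epimers at the phosphonate carbon) | CC(C(=O)O[C@@H]1C[C@@H](OC(C)=O)[C@@]2(C)[C@@H]3C(=O)C=C(C)[C@H]2[C@@H]3C1(C)C)P(=O)(OCC(F)(F)F)OCC(F)(F)F
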